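Locants used throughout: chromanone O1–C8a (ring A = C4a–C8a, ring C = O1–C4), ring B C1'–C6', piperidine N1''–C6''. Compound numbers are those of the steps below.

## The problem

Compound 19 is a (2S)-flavanone of the naringenin type whose C6 carries an (S)-1-methylpiperidin-2-yl group through a C6–C2'' bond wedged between the C5 and C7 hydroxyls. The two stereocentres, C2 and C2'', lie six bonds apart on opposite sides of ring A, so neither can steer the other and each needs its own external source of asymmetry. Regiochemistry must also be decided: the oxygen para to the piperidine-bearing carbon has to become O1, because closure through an ortho oxygen would place the piperidine at C8. Two parts are fragile. C2 is β to the C4 ketone and is lost by retro-oxa-Michael opening in base, most easily once the C5 hydroxyl is free. The C2''–N1'' bond is the benzylic bond of a phenolic Mannich base on a phloroglucinol ring and can ionise when the phenols are free and the compound is heated or held in strong acid. The phenols are therefore uncovered only in the last step. Joining a 2,6-dioxygenated aryl carbon directly to a secondary sp3 carbon would be a crowded coupling, but the structure offers a way round it: C2'' bears N1'', C3'' and C6, and C6 sits on the local symmetry axis of ring A (O5 and O7 are equivalent until ring C is fused). The C6–C2'' bond can therefore be bought as the formyl group of 2,4,6-trihydroxybenzaldehyde, C2'' becoming an imine carbon that accepts C3'' and whose nitrogen then closes onto C6''.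

## Retrosynthesis

**19 ⇒ 18 (three O–benzyl bonds).** O5, O7 and O4' are carried as benzyl ethers to the end and released together by neutral hydrogenolysis. Acid-labile or Lewis-acid-labile groups would put C2 and the C2''–N1'' bond at risk in the last step. The precursor 18 has no free phenol, so neither stereocentre is labile before this point. The forward step must stop at debenzylation.

**18 ⇒ 16 + 17 (C2–C1').** Cutting the aryl–C2 bond leads to chromone 16 and boronic acid 17, and C2 is set by a rhodium-catalysed asymmetric conjugate arylation. The neighbouring cut, O1–C2 through a chalcone, would create C2 in a reversible oxa-Michael step for which catalyst control on unactivated chalcones is modest. The conjugate arylation is irreversible under base-free conditions and has direct precedent on chromones. Ring C of 16 is flat and ring B arrives as a purchasable piece. The forward reaction must override the remote C2'' centre, tolerate the tertiary amine and avoid ring opening.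

**16 ⇒ 14 (O1–C2 and C2–C3).** C2 is a one-carbon unit from DMF dimethyl acetal; the enaminone 15 closes onto the ortho hydroxyl with loss of dimethylamine. In 14 the C8a hydroxyl is the only free phenol, so ring C can close in one direction only and the 6-substitution is fixed. The precursor is a plain 2-hydroxyacetophenone.

**14 ⇒ 13 (C4–C4a).** Friedel–Crafts acetylation of phenol 13. Its two open ring positions are equivalent and both ortho to the free hydroxyl, so there is no regiochemical choice. The forward step needs a Lewis acid mild enough for two benzyl ethers and a benzylic amine.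

**13 ⇒ 12 ⇒ 11 ⇒ 10 (O–Si, N–CH3, N–S).** Three functional-group steps. The order matters: the nitrogen is methylated while every phenol is capped, because a free phloroglucinol-type ring would compete for formaldehyde, and the silyl ether is removed only afterwards to expose the single phenol that becomes O1.

**10 ⇒ 6 + 8 (C2''–C3'' and N1''–C6'').** This is the strategic cut. Cutting C6–C2'' instead would require the hindered aryl–C(sp3) bond to be formed. Cutting only N1''–C2'' would ask for stereocontrol at a carbon that can re-ionise. The chosen cut leaves an aldimine of a symmetric arene (6) and a four-carbon Grignard reagent (8). The forward reaction asks for facial control by the sulfinyl group and an N-alkylation in the same flask.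

**6 ⇒ 4 + 5; 4 ⇒ 2 ⇒ 1; 8 ⇐ 7.** The C=N bond comes from aldehyde 4 and (R)-tert-butanesulfinamide 5. In 1 the para hydroxyl is the most acidic and least hindered, so it is silylated first (2); this marks the future O1. The two ortho hydroxyls are then benzylated under neutral conditions (4, through 3). Reagent 8 comes from 7 by magnesium insertion into the C–Br bond.

## Roads not taken

**Alternative 1:** The cut runs through O1–C8a and C4–C4a, so ring C is annulated onto a ring-A aryne. CsF would unmask the C4a–C8a aryne from the ortho-silyl aryl triflate A3; the alkoxide of the (S)-β-hydroxy ester A2 would add at C8a, away from the C5 ether, and the C4a carbanion would attack the ester to give the protected flavanone A1 in one operation.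
- Merits: the route is convergent, C2 comes in a building block whose C–O bond is never broken, and the position of the aryne fixes the 6-regiochemistry.
- Weak points: A3 is a hexasubstituted benzene that already holds the piperidine stereocentre, so the piperidine problem is only moved, and silyl and triflate groups must be placed side by side on a crowded ring. The alkoxide of A2 is prone to retro-aldol cleavage and to elimination to the cinnamate under fluoride. The aryl anion can be quenched by the acidic α-CH2 instead of acylating. Removal of Boc and the methoxymethyl ethers needs acid on a free phenolic Mannich base, after which the nitrogen must be methylated with phenols free.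
- Comparison: in convergence and in how C2 is secured this road is better than the chosen plan, which sets C2 late by catalysis. The chosen plan sets against it a cheap symmetric ring-A precursor, a key step of a well-tried class, and an end game in which phenols appear only in the last step.

**Alternative 2:** The cut is N1''–C2''. A chiral BINOL-derived phosphoric acid would dehydrate the benzylic alcohol A5 to an ortho-quinone methide and guide the carbamate nitrogen onto C2'', closing the piperidine as A4.
- Merits: the step is catalytic with no auxiliary, A5 is quickly made from a phloroglucinol monoether, and the Boc group could be reduced to N-methyl with LiAlH4 in one step, one fewer than sulfinyl removal plus reductive methylation.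
- Weak points: the quinone methide has β-hydrogens and can tautomerise to a vinylphenol, and the carbamate is a weak nucleophile. A4 is itself a phenolic Mannich base that the same acid can re-ionise, so its enantiomeric purity rests on kinetic control that cannot be enforced. A4 also has free ortho hydroxyls and a capped para oxygen, the reverse of what the ring-C construction needs, so protecting groups must be exchanged before the 6-regiochemistry is secure.
- Comparison: this road is better in atom economy and in the N-methylation. The chosen plan sets against it a stereocentre formed while all ring oxygens are capped, so the C2''–N1'' bond cannot reopen; diastereomers that can be separated; and an oxygen pattern that already marks O1.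

**Alternative 3:** Ring A is cut at C5–C6, C7–C8 and C4a–C5. Irradiation of diazoketone A7 would trigger a Wolff rearrangement to a vinylketene, which adds to the siloxyalkyne A8; four-electron opening and six-electron closure (Danheiser benzannulation) would give A6 with ring A built onto a preformed ring C.
- Merits: the substitution pattern of ring A, including the free C5 hydroxyl next to a silylated O7, is written into the reaction; there is no 6/8 ambiguity; both stereocentres come from the fragments.
- Weak points: A7 holds a light-absorbing enone and a C2 centre β to a ketone, so cycloaddition and ring opening compete. A8 carries a branched piperidinyl group on the alkyne carbon that must bond to the ketene carbon, and the new ring is hexasubstituted. Each fragment needs its own multi-step asymmetric synthesis, and Boc must still be exchanged for methyl afterwards.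
- Comparison: in regiochemical certainty this road is at least the equal of the chosen plan and it is more convergent. The chosen plan sets against it a much shorter sequence from purchasable materials and a key step that is routine for this ring size.

Key step: step 5

Remark on the chemistry: 8 is prepared fresh from 7 (counted as step 4) because the key step depends on its titre, and 19 is targeted as the free base with (S) configuration at both C2 and C2''.

## Route

Step 1
Reactants: 1 2,4,6-trihydroxybenzaldehyde
Product: 2 2,6-dihydroxy-4-[(triisopropylsilyl)oxy]benzaldehyde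
Conditions: i-Pr3SiCl (1.0 equiv), imidazole, DMF, 0 °C
Reagents that add atoms: triisopropylsilyl chloride, CC(C)[Si](Cl)(C(C)C)C(C)C
Why: Selective O-silylation; the C4 hydroxyl is para to the formyl group, hence the most acidic, and is the only one neither hydrogen-bonded to nor flanked by the carbonyl, so the bulky silyl chloride should take it first and mark the future O1.

Step 2
Reactants: 2 2,6-dihydroxy-4-[(triisopropylsilyl)oxy]benzaldehyde
Product: 4 2,6-bis(benzyloxy)-4-[(triisopropylsilyl)oxy]benzaldehyde, via mono-benzyl ether 3 (not isolated)
Conditions: BnOH, PPh3, DIAD, THF, 0 °C → rt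
Reagents that add atoms: benzyl alcohol, OCc1ccccc1
Why: Mitsunobu etherification of the two acidic salicylaldehyde-type hydroxyls; the neutral conditions avoid the carbonate bases that could strip an aryl silyl ether para to a formyl group.

Step 3
Reactants: 4 2,6-bis(benzyloxy)-4-[(triisopropylsilyl)oxy]benzaldehyde; 5 (R)-2-methylpropane-2-sulfinamide
Product: 6 (R,E)-N-{2,6-bis(benzyloxy)-4-[(triisopropylsilyl)oxy]benzylidene}-2-methylpropane-2-sulfinamide
Conditions: Ti(OEt)4, THF, 65 °C
Reagents that add atoms: none
Why: Ti(OEt)4-mediated condensation of an aldehyde with tert-butanesulfinamide; the Lewis acid activates the hindered, electron-rich aldehyde and takes up the water, and only the E-aldimine is expected. The sulfur configuration is untouched.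

Step 4
Reactants: 7 1-bromo-4-chlorobutane
Product: 8 4-chlorobutylmagnesium bromide
Conditions: Mg turnings, I2 (cat.), THF, 20–30 °C; solution titrated and used at once
Reagents that add atoms: magnesium, [Mg]
Why: Grignard formation; magnesium inserts into the C–Br bond much faster than into C–Cl, and a 4-chloroalkyl Grignard reagent neither eliminates nor cyclises at this temperature.

Step 5
Reactants: 6 (R,E)-N-{2,6-bis(benzyloxy)-4-[(triisopropylsilyl)oxy]benzylidene}-2-methylpropane-2-sulfinamide; 8 4-chlorobutylmagnesium bromide
Product: 10 (2S)-2-{2,6-bis(benzyloxy)-4-[(triisopropylsilyl)oxy]phenyl}-1-[(R)-tert-butylsulfinyl]piperidine, via open-chain chloro sulfinamide 9 (not isolated)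
Conditions: 8 (2.5 equiv, THF), toluene, −78 → 0 °C; then KN(SiMe3)2, THF, 0 °C → rt
Reagents that add atoms: none
Why: The alkyl group of 8 adds to the C=N carbon of 6 through a closed six-membered chair in which magnesium is held by the sulfinyl oxygen and the tert-butyl group is equatorial; this forms C2''–C3'' and gives the magnesium salt of 9. KN(SiMe3)2 then turns this into the more nucleophilic potassium sulfinamide, whose nitrogen displaces the primary chloride and forms N1''–C6''. The closest known reaction type is the diastereoselective addition of Grignard reagents to N-tert-butanesulfinyl aldimines in which one partner carries an ω-chloroalkyl chain, followed by base-induced cyclisation to 2-substituted pyrrolidines and piperidines. The piperidine closes by 6-exo-tet N-alkylation. C2'' is controlled by the sulfur stereocentre: in the chelated chair the (R)-sulfinyl group leaves the Si face of the E-aldimine open, and with the priorities N > aryl > alkyl > H this gives (S). The step needs facial selectivity at C=N, secured by running the addition in toluene so that the sulfinyl oxygen and not an ortho benzyloxy oxygen holds the magnesium, and chemoselectivity, secured because an alkyl chloride, a silyl ether and benzyl ethers do not react with a Grignard reagent at these temperatures. No regiochemical question arises because the aryl ring of 6 is symmetric, and any minor C2'' epimer is a diastereomer of 10 that can be removed by chromatography.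

Step 6
Reactants: 10 (2S)-2-{2,6-bis(benzyloxy)-4-[(triisopropylsilyl)oxy]phenyl}-1-[(R)-tert-butylsulfinyl]piperidine
Product: 11 (2S)-2-{2,6-bis(benzyloxy)-4-[(triisopropylsilyl)oxy]phenyl}piperidine
Conditions: HCl (4 M in dioxane), MeOH, 0 °C, short; aq. NH3 work-up
Reagents that add atoms: none
Why: Acidic methanolysis of the N–S bond, the standard removal of the tert-butanesulfinyl group; it is fast at 0 °C, where the aryl silyl ether, the benzyl ethers and the benzylic C2''–N1'' bond should hold, and acid–base extraction removes the sulfinate ester. C2'' is not involved.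

Step 7
Reactants: 11 (2S)-2-{2,6-bis(benzyloxy)-4-[(triisopropylsilyl)oxy]phenyl}piperidine
Product: 12 (2S)-2-{2,6-bis(benzyloxy)-4-[(triisopropylsilyl)oxy]phenyl}-1-methylpiperidine
Conditions: aq. HCHO, NaBH(OAc)3, ClCH2CH2Cl, rt
Reagents that add atoms: formaldehyde, C=O
Why: Reductive amination methylates the secondary amine once only; it is run while every phenol is capped so that the electron-rich ring cannot be hydroxymethylated.

Step 8
Reactants: 12 (2S)-2-{2,6-bis(benzyloxy)-4-[(triisopropylsilyl)oxy]phenyl}-1-methylpiperidine
Product: 13 3,5-bis(benzyloxy)-4-[(2S)-1-methylpiperidin-2-yl]phenol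
Conditions: Bu4NF, THF, 0 °C
Reagents that add atoms: none
Why: Fluoride cleavage of the aryl silyl ether; benzyl ethers and the tertiary amine are inert, and the single phenol released is the oxygen para to C2'', the future O1.

Step 9
Reactants: 13 3,5-bis(benzyloxy)-4-[(2S)-1-methylpiperidin-2-yl]phenol
Product: 14 1-{2,4-bis(benzyloxy)-6-hydroxy-3-[(2S)-1-methylpiperidin-2-yl]phenyl}ethan-1-one
Conditions: Ac2O, BF3·OEt2, CH2Cl2, 0 °C → rt; then 1 M NaOH, MeOH (work-up)
Reagents that add atoms: acetic anhydride, CC(=O)OC(C)=O
Why: Friedel–Crafts acetylation (with O-acetylation and Fries-type transfer) of a phloroglucinol-type phenol needs only BF3·OEt2 at or below room temperature. The two open ring positions are equivalent and both ortho to the free hydroxyl, so only one ketone can form. The basic work-up frees the ketone from boron and cleaves any aryl acetate.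

Step 10
Reactants: 14 1-{2,4-bis(benzyloxy)-6-hydroxy-3-[(2S)-1-methylpiperidin-2-yl]phenyl}ethan-1-one
Product: 16 5,7-bis(benzyloxy)-6-[(2S)-1-methylpiperidin-2-yl]-4H-chromen-4-one, via enaminone 15 (not isolated)
Conditions: Me2NCH(OMe)2, toluene, 80 °C; then conc. HCl, CH2Cl2, rt; aq. NaOH work-up
Reagents that add atoms: N,N-dimethylformamide dimethyl acetal, COC(OC)N(C)C
Why: Enaminone formation at the acetyl methyl group, then acid-promoted addition of the ortho hydroxyl and loss of dimethylamine, is the standard chromone synthesis from 2-hydroxyacetophenones. Because the C8a hydroxyl is the only free phenol, ring C closes in one direction and the piperidine ends at C6.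

Step 11
Reactants: 16 5,7-bis(benzyloxy)-6-[(2S)-1-methylpiperidin-2-yl]-4H-chromen-4-one; 17 [4-(benzyloxy)phenyl]boronic acid
Product: 18 (2S)-5,7-bis(benzyloxy)-2-[4-(benzyloxy)phenyl]-6-[(2S)-1-methylpiperidin-2-yl]-2,3-dihydro-4H-chromen-4-one
Conditions: [Rh(OH)(C8H12)]2 (C8H12 = cycloocta-1,5-diene; cat.), (S)-MeO-F12-BIPHEP, toluene/H2O, 30 °C
Reagents that add atoms: none
Why: Hayashi–Miyaura conjugate addition; rhodium-catalysed asymmetric 1,4-addition of arylboronic acids to chromones is an established route to 2-arylchroman-4-ones, and the electron-poor ligand (S)-6,6'-dimethoxy-2,2'-bis[bis(3,4,5-trifluorophenyl)phosphino]-1,1'-biphenyl is chosen for the low electrophilicity of a 5,7-dialkoxychromone. C2 is set by the catalyst: the (S) ligand is chosen by analogy with cyclic enones, where it delivers the aryl group to the enone face that corresponds here to (2S), and the ligand antipode would be used should the sense prove opposite. The remote C2'' centre is not expected to interfere, and the base-free medium guards against ring opening of the product.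

Step 12
Reactants: 18 (2S)-5,7-bis(benzyloxy)-2-[4-(benzyloxy)phenyl]-6-[(2S)-1-methylpiperidin-2-yl]-2,3-dihydro-4H-chromen-4-one
Product: 19 (2S)-5,7-dihydroxy-2-(4-hydroxyphenyl)-6-[(2S)-1-methylpiperidin-2-yl]-2,3-dihydro-4H-chromen-4-one
Conditions: H2 (1 atm), Pd/C (10% palladium on carbon), EtOAc/MeOH, rt
Reagents that add atoms: none
Why: Hydrogenolysis of the three aryl benzyl ethers under neutral conditions at room temperature should spare the C4 ketone, the O1–C2 bond and the hindered C2''–N1'' bond if stopped at full debenzylation. Neither stereocentre is touched, and 19 is isolated without heating.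

## Compound list

1 | 2,4,6-trihydroxybenzaldehyde | O=Cc1c(O)cc(O)cc1O | starting material
2 | 2,6-dihydroxy-4-[(triisopropylsilyl)oxy]benzaldehyde | O=Cc1c(O)cc(O[Si](C(C)C)(C(C)C)C(C)C)cc1O | intermediate
3 | 2-(benzyloxy)-6-hydroxy-4-[(triisopropylsilyl)oxy]benzaldehyde | O=Cc1c(O)cc(O[Si](C(C)C)(C(C)C)C(C)C)cc1OCc1ccccc1 | intermediate (not isolated)
4 | 2,6-bis(benzyloxy)-4-[(triisopropylsilyl)oxy]benzaldehyde | O=Cc1c(OCc2ccccc2)cc(O[Si](C(C)C)(C(C)C)C(C)C)cc1OCc1ccccc1 | intermediate
5 | (R)-2-methylpropane-2-sulfinamide | CC(C)(C)[S@](N)=O | starting material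
6 | (R,E)-N-{2,6-bis(benzyloxy)-4-[(triisopropylsilyl)oxy]benzylidene}-2-methylpropane-2-sulfinamide | CC(C)(C)[S@@](=O)/N=C/c1c(OCc2ccccc2)cc(O[Si](C(C)C)(C(C)C)C(C)C)cc1OCc1ccccc1 | intermediate
7 | 1-bromo-4-chlorobutane | ClCCCCBr | starting material
8 | 4-chlorobutylmagnesium bromide | ClCCCC[Mg]Br | intermediate
9 | (R)-N-[(1S)-1-{2,6-bis(benzyloxy)-4-[(triisopropylsilyl)oxy]phenyl}-5-chloropentyl]-2-methylpropane-2-sulfinamide (present as its N-metal salt) | CC(C)(C)[S@@](=O)N[C@@H](CCCCCl)c1c(OCc2ccccc2)cc(O[Si](C(C)C)(C(C)C)C(C)C)cc1OCc1ccccc1 | intermediate (not isolated)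
10 | (2S)-2-{2,6-bis(benzyloxy)-4-[(triisopropylsilyl)oxy]phenyl}-1-[(R)-tert-butylsulfinyl]piperidine | CC(C)(C)[S@@](=O)N1CCCC[C@H]1c1c(OCc2ccccc2)cc(O[Si](C(C)C)(C(C)C)C(C)C)cc1OCc1ccccc1 | intermediate
11 | (2S)-2-{2,6-bis(benzyloxy)-4-[(triisopropylsilyl)oxy]phenyl}piperidine | N1CCCC[C@H]1c1c(OCc2ccccc2)cc(O[Si](C(C)C)(C(C)C)C(C)C)cc1OCc1ccccc1 | intermediate
12 | (2S)-2-{2,6-bis(benzyloxy)-4-[(triisopropylsilyl)oxy]phenyl}-1-methylpiperidine | CN1CCCC[C@H]1c1c(OCc2ccccc2)cc(O[Si](C(C)C)(C(C)C)C(C)C)cc1OCc1ccccc1 | intermediate
13 | 3,5-bis(benzyloxy)-4-[(2S)-1-methylpiperidin-2-yl]phenol | CN1CCCC[C@H]1c1c(OCc2ccccc2)cc(O)cc1OCc1ccccc1 | intermediate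
14 | 1-{2,4-bis(benzyloxy)-6-hydroxy-3-[(2S)-1-methylpiperidin-2-yl]phenyl}ethan-1-one | CN1CCCC[C@H]1c1c(OCc2ccccc2)cc(O)c(C(C)=O)c1OCc1ccccc1 | intermediate
15 | (2E)-1-{2,4-bis(benzyloxy)-6-hydroxy-3-[(2S)-1-methylpiperidin-2-yl]phenyl}-3-(dimethylamino)prop-2-en-1-one | CN1CCCC[C@H]1c1c(OCc2ccccc2)cc(O)c(C(=O)/C=C/N(C)C)c1OCc1ccccc1 | intermediate (not isolated)
16 | 5,7-bis(benzyloxy)-6-[(2S)-1-methylpiperidin-2-yl]-4H-chromen-4-one | CN1CCCC[C@H]1c1c(OCc2ccccc2)cc2occc(=O)c2c1OCc1ccccc1 | intermediate
17 | [4-(benzyloxy)phenyl]boronic acid | OB(O)c1ccc(OCc2ccccc2)cc1 | starting material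
18 | (2S)-5,7-bis(benzyloxy)-2-[4-(benzyloxy)phenyl]-6-[(2S)-1-methylpiperidin-2-yl]-2,3-dihydro-4H-chromen-4-one | CN1CCCC[C@H]1c1c(OCc2ccccc2)cc2c(c1OCc1ccccc1)C(=O)C[C@@H](c1ccc(OCc3ccccc3)cc1)O2 | intermediate
19 | (2S)-5,7-dihydroxy-2-(4-hydroxyphenyl)-6-[(2S)-1-methylpiperidin-2-yl]-2,3-dihydro-4H-chromen-4-one | CN1CCCC[C@H]1c1c(O)cc2c(c1O)C(=O)C[C@@H](c1ccc(O)cc1)O2 | target

## Step count and least certain steps

Total: 12 steps. Longest linear sequence: 11 steps (1 → 19 through steps 1–3 and 5–12); step 4 is a one-step side branch.

**Step 5 (key step).** The most likely failure is erosion or reversal of facial selectivity, because an ortho benzyloxy oxygen can compete with the sulfinyl oxygen for magnesium and open a second chelated pathway. Slow addition to a hindered, electron-rich aldimine with competing β-hydride reduction, and incomplete N-alkylation, are lesser concerns. Fallback: if the ortho-alkoxy pathway dominates, the stereocontrolling reagent is changed. Setting out from aldehyde 4, condensation with (S)-2-methylpropane-2-sulfinamide and Ti(OEt)4 would give the (S,E)-N-sulfinyl aldimine F1. Addition of 8 would give the open-chain (S)-sulfinyl chloropentyl amide F2 (not isolated), and KN(SiMe3)2 would close it to the (S)-sulfinyl (2S)-piperidine F3. Treatment with HCl in MeOH returns to the route at amine 11.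

**Step 9.** The Lewis acid may cause loss or carbon-migration of a benzyl group on the very electron-rich ring, ionisation at the benzylic C2''–N1'' bond with scrambling of C2'', or a second acylation. Fallback: setting out from phenol 13, Vilsmeier–Haack formylation (POCl3, DMF, 0 °C) would give 2,4-bis(benzyloxy)-6-hydroxy-3-[(2S)-1-methylpiperidin-2-yl]benzaldehyde F4. Excess MeMgBr would give the 1-aryl-ethanol F5, and MnO2 oxidation of this benzylic alcohol returns to the route at ketone 14. No Lewis acid stronger than the iminium salt is used and every step is run at or below room temperature.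

**Step 11.** Insertion of the 5,7-dialkoxychromone into the aryl–rhodium bond may be slow, so protodeboronation of 17 could consume the reagent; face selectivity may be insufficient; and any base-induced ring opening of the product would erode C2. Fallback: setting out from ketone 14, Claisen–Schmidt condensation with 4-(benzyloxy)benzaldehyde (KOH, EtOH) would give the 2'-hydroxychalcone F6. Oxa-Michael closure (NaOAc, EtOH, reflux) would give 18 together with its (2R) epimer F7. These are diastereomers because of C2'' and would be separated by chromatography, with F7 returned to the closure conditions for re-equilibration. The route is rejoined at 18.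

**Step 12.** Over-reduction is the main risk: hydrogenolysis of the benzylic O1–C2 bond or of the benzylic C2''–N1'' bond. The tertiary amine may also slow the catalyst and invite forcing conditions. Fallback: setting out from 18, Lewis-acid debenzylation with BCl3 and pentamethylbenzene as benzyl-cation scavenger (CH2Cl2, −78 °C) leads directly to 19. This fallback makes no new compound (F0).

## Further compounds

F1 | step 5 | (S,E)-N-{2,6-bis(benzyloxy)-4-[(triisopropylsilyl)oxy]benzylidene}-2-methylpropane-2-sulfinamide | CC(C)(C)[S@](=O)/N=C/c1c(OCc2ccccc2)cc(O[Si](C(C)C)(C(C)C)C(C)C)cc1OCc1ccccc1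
F2 | step 5 | (S)-N-[(1S)-1-{2,6-bis(benzyloxy)-4-[(triisopropylsilyl)oxy]phenyl}-5-chloropentyl]-2-methylpropane-2-sulfinamide | CC(C)(C)[S@](=O)N[C@@H](CCCCCl)c1c(OCc2ccccc2)cc(O[Si](C(C)C)(C(C)C)C(C)C)cc1OCc1ccccc1
F3 | step 5 | (2S)-2-{2,6-bis(benzyloxy)-4-[(triisopropylsilyl)oxy]phenyl}-1-[(S)-tert-butylsulfinyl]piperidine | CC(C)(C)[S@](=O)N1CCCC[C@H]1c1c(OCc2ccccc2)cc(O[Si](C(C)C)(C(C)C)C(C)C)cc1OCc1ccccc1
F4 | step 9 | 2,4-bis(benzyloxy)-6-hydroxy-3-[(2S)-1-methylpiperidin-2-yl]benzaldehyde | CN1CCCC[C@H]1c1c(OCc2ccccc2)cc(O)c(C=O)c1OCc1ccccc1
F5 | step 9 | 1-{2,4-bis(benzyloxy)-6-hydroxy-3-[(2S)-1-methylpiperidin-2-yl]phenyl}ethan-1-ol (both carbinol epimers) | CN1CCCC[C@H]1c1c(OCc2ccccc2)cc(O)c(C(C)O)c1OCc1ccccc1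
F6 | step 11 | (2E)-1-{2,4-bis(benzyloxy)-6-hydroxy-3-[(2S)-1-methylpiperidin-2-yl]phenyl}-3-[4-(benzyloxy)phenyl]prop-2-en-1-one | CN1CCCC[C@H]1c1c(OCc2ccccc2)cc(O)c(C(=O)/C=C/c2ccc(OCc3ccccc3)cc2)c1OCc1ccccc1
F7 | step 11 | (2R)-5,7-bis(benzyloxy)-2-[4-(benzyloxy)phenyl]-6-[(2S)-1-methylpiperidin-2-yl]-2,3-dihydro-4H-chromen-4-one | CN1CCCC[C@H]1c1c(OCc2ccccc2)cc2c(c1OCc1ccccc1)C(=O)C[C@H](c1ccc(OCc3ccccc3)cc1)O2
F0 | step 12 | none | none
A1 | alternative 1 | tert-butyl (2S)-2-{(2S)-5,7-bis(methoxymethoxy)-2-[4-(methoxymethoxy)phenyl]-4-oxo-3,4-dihydro-2H-chromen-6-yl}piperidine-1-carboxylate | CC(C)(C)OC(=O)N1CCCC[C@H]1c1c(OCOC)cc2c(c1OCOC)C(=O)C[C@@H](c1ccc(OCOC)cc1)O2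
A2 | alternative 1 | methyl (3S)-3-hydroxy-3-[4-(methoxymethoxy)phenyl]propanoate | COC(=O)C[C@H](O)c1ccc(OCOC)cc1
A3 | alternative 1 | tert-butyl (2S)-2-[2,6-bis(methoxymethoxy)-4-{[(trifluoromethyl)sulfonyl]oxy}-3-(trimethylsilyl)phenyl]piperidine-1-carboxylate | CC(C)(C)OC(=O)N1CCCC[C@H]1c1c(OCOC)cc(OS(=O)(=O)C(F)(F)F)c([Si](C)(C)C)c1OCOC
A4 | alternative 2 | tert-butyl (2S)-2-[4-(benzyloxy)-2,6-dihydroxyphenyl]piperidine-1-carboxylate | CC(C)(C)OC(=O)N1CCCC[C@H]1c1c(O)cc(OCc2ccccc2)cc1O
A5 | alternative 2 | tert-butyl {5-[4-(benzyloxy)-2,6-dihydroxyphenyl]-5-hydroxypentyl}carbamate (racemic) | CC(C)(C)OC(=O)NCCCCC(O)c1c(O)cc(OCc2ccccc2)cc1O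
A6 | alternative 3 | tert-butyl (2S)-2-{(2S)-2-[4-(benzyloxy)phenyl]-5-hydroxy-4-oxo-7-[(triisopropylsilyl)oxy]-3,4-dihydro-2H-chromen-6-yl}piperidine-1-carboxylate | CC(C)(C)OC(=O)N1CCCC[C@H]1c1c(O[Si](C(C)C)(C(C)C)C(C)C)cc2c(c1O)C(=O)C[C@@H](c1ccc(OCc3ccccc3)cc1)O2
A7 | alternative 3 | (2S)-2-[4-(benzyloxy)phenyl]-6-(diazoacetyl)-2,3-dihydro-4H-pyran-4-one | [N-]=[N+]=CC(=O)C1=CC(=O)C[C@@H](c2ccc(OCc3ccccc3)cc2)O1
A8 | alternative 3 | tert-butyl (2S)-2-{[(triisopropylsilyl)oxy]ethynyl}piperidine-1-carboxylate | CC(C)(C)OC(=O)N1CCCC[C@H]1C#CO[Si](C(C)C)(C(C)C)C(C)C
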